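**Strategy.** The route rests on reading the C2''–OH bond of the C6 side chain as a masked C2''–Si bond. That chain is a prenyl group hydrated at its less substituted alkene carbon, and on ring A only this prenyl group sits ortho to O5; the identical one on C8 does not. A dimethylsilyl hydride hung on O5 is therefore added across the C2''=C3'' alkene by a chiral rhodium catalyst. In one operation this picks the C6 prenyl group, closes a six-membered ring (Si, O5, C5, C6, C1'', C2'') and sets the C2'' stereocentre; oxidation then swaps silicon for oxygen with retention. The precursor is the 5-O-dimethylsilyl ether of 7,4'-bis(methoxymethyl)-protected 6,8-diprenylgenistein.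

Key step: step 5

Assumption: the sense of induction of BINAP in this ring closure cannot be foreseen; the route is written for the ligand enantiomer that delivers the (S) silane 8, which a first run would identify.

Remark: the acetals are put on before the iodination, so that ring B cannot be iodinated next to a free 4'-hydroxyl and ring A keeps its free, ortho/para-directing 5-hydroxyl. The ring made in the key step is a cyclic aryl silyl ether (a 1,2-oxasilinane) and is named so.

Step 1
Reactants: 1 genistein
Product: 2 5-hydroxy-7,4'-bis(methoxymethoxy)isoflavone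
Conditions: MOMCl (2.3 equiv), K2CO3, acetone, 0 °C → rt
Reagents that add atoms: chloromethyl methyl ether (MOMCl), COCCl
Why: Williamson-type O-alkylation is selective for the acidic 7- and 4'-hydroxyls, because the 5-hydroxyl is held in a hydrogen bond to the C4 carbonyl and stays free for the later tether.

Step 2
Reactants: 2 5-hydroxy-7,4'-bis(methoxymethoxy)isoflavone
Product: 3 5-hydroxy-6,8-diiodo-7,4'-bis(methoxymethoxy)isoflavone
Conditions: NIS (2.3 equiv), DMF, 0 → 40 °C, dark
Reagents that add atoms: N-iodosuccinimide (NIS), O=C1CCC(=O)N1I
Why: Electrophilic aromatic iodination should take the two open positions of ring A, C6 (ortho) and C8 (para) to the free 5-hydroxyl, while ring B with its single acetal-protected oxygen is far less nucleophilic and the acetals survive the acid-free medium.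

Step 3
Reactants: 3 5-hydroxy-6,8-diiodo-7,4'-bis(methoxymethoxy)isoflavone; 4 tributyl(3-methylbut-2-en-1-yl)stannane
Product: 5 5-hydroxy-7,4'-bis(methoxymethoxy)-6,8-bis(3-methylbut-2-en-1-yl)isoflavone
Conditions: Pd(PPh3)4 (10 mol %), 4 (2.6 equiv), DMF, 95 °C
Reagents that add atoms: none
Why: Twofold Migita–Kosugi–Stille coupling: the aryl iodides add readily to zerovalent palladium, the chelated phenol is tolerated, and reductive elimination at the unsubstituted allyl terminus should give the linear prenyl groups.

Step 4
Reactants: 5 5-hydroxy-7,4'-bis(methoxymethoxy)-6,8-bis(3-methylbut-2-en-1-yl)isoflavone; 6 chlorodimethylsilane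
Product: 7 5-(dimethylsilyloxy)-7,4'-bis(methoxymethoxy)-6,8-bis(3-methylbut-2-en-1-yl)isoflavone
Conditions: Et3N, DMAP (cat.), CH2Cl2, 0 °C → rt; pentane, filtration under Ar, used crude at once
Reagents that add atoms: none
Why: O-silylation of a phenol with a small chlorosilane under amine/DMAP catalysis should overcome the hydrogen bond of the 5-hydroxyl; the moisture-sensitive Si–H ether is freed from ammonium chloride by filtration and is not chromatographed, so that neither water nor chloride reaches the cationic catalyst of the next step.

Step 5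
Reactants: 7 5-(dimethylsilyloxy)-7,4'-bis(methoxymethoxy)-6,8-bis(3-methylbut-2-en-1-yl)isoflavone
Product: 8 cyclic silyl ether in which SiMe2 bridges O5 and C2'' (six-membered 1,2-oxasilinane ring of Si, O5, C5, C6, C1'', C2''; isopropyl on C2'', S), otherwise 7,4'-bis(methoxymethoxy)-8-(3-methylbut-2-en-1-yl)isoflavone
Conditions: [Rh(cod)2]BF4 (5 mol %), BINAP (6 mol %; enantiomer chosen for the S configuration of 8), H2 pre-activation then Ar, dry acetone (0.02 M), 25 → 50 °C
Reagents that add atoms: none
Why: Proposed new method: the cationic BINAP–rhodium fragment (monovalent rhodium, freed from cyclooctadiene by brief hydrogenation) should add oxidatively into the Si–H bond, bind the C2''=C3'' alkene that the O5 tether holds next to it, insert it into the Rh–Si bond so that silicon goes to C2'' and rhodium to C3'', and release the ring by C3''–H reductive elimination. The closest known reaction type is the enantioselective intramolecular hydrosilylation of alkenyl silyl ethers with cationic bisphosphine–rhodium catalysts followed by Tamao oxidation, which is established for five-membered closures onto less substituted alkenes but not for this ring size or a trisubstituted alkene. The one ring formed (Si, O5, C5, C6, C1'', C2'') closes in the 6-exo mode, since the 7-endo alternative would place silicon on the fully substituted C3'' and is disfavoured by both sterics and tether length. The new C2'' stereocentre (S) is fixed in the alkene insertion, and the chiral pocket of the BINAP ligand is the only source of facial bias because the substrate has no other stereocentre. Site selectivity between the two identical prenyl groups is secured by the substrate, as the Si–H group on O5 can reach only the C6 prenyl group and intermolecular addition to the hindered C8 prenyl alkene is slow. The step also needs chemoselectivity against reduction of the pyranone C4 carbonyl or C2=C3 bond lying peri to O5, which rests on the low electrophilicity of this vinylogous ester and on working dilute at the lowest temperature that gives turnover.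

Step 6
Reactants: 8 cyclic silyl ether (S at C2'')
Product: 9 5-hydroxy-6-[(2S)-2-hydroxy-3-methylbutyl]-7,4'-bis(methoxymethoxy)-8-(3-methylbut-2-en-1-yl)isoflavone
Conditions: 30% aq H2O2, KF, KHCO3, THF/MeOH, 40 °C
Reagents that add atoms: hydrogen peroxide, OO
Why: Tamao–Fleming oxidation of an aryloxy(dialkyl)silane: fluoride-activated silicon takes up hydroperoxide and C2'' migrates from silicon to oxygen with retention, so the (S) carbinol should result while hydrolysis of the Si–O bonds frees the 5-hydroxyl; the acetals and the electron-rich prenyl alkene are inert to buffered peroxide.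

Step 7
Reactants: 9 5-hydroxy-6-[(2S)-2-hydroxy-3-methylbutyl]-7,4'-bis(methoxymethoxy)-8-(3-methylbut-2-en-1-yl)isoflavone
Product: 10 6-[(2S)-2-hydroxy-3-methylbutyl]-5-methoxy-7,4'-bis(methoxymethoxy)-8-(3-methylbut-2-en-1-yl)isoflavone
Conditions: MeI (5 equiv), K2CO3, DMF, 40 °C
Reagents that add atoms: iodomethane (MeI), CI
Why: Williamson methylation of the only phenolic hydroxyl; carbonate does not deprotonate the secondary alcohol, and excess iodomethane in DMF should overcome the hydrogen bond to the C4 carbonyl.

Step 8
Reactants: 10 6-[(2S)-2-hydroxy-3-methylbutyl]-5-methoxy-7,4'-bis(methoxymethoxy)-8-(3-methylbut-2-en-1-yl)isoflavone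
Product: 11 7-hydroxy-6-[(2S)-2-hydroxy-3-methylbutyl]-3-(4-hydroxyphenyl)-5-methoxy-8-(3-methylbut-2-en-1-yl)-4H-chromen-4-one (CNP0323282.1)
Conditions: HCl (1 M in MeOH), 40 °C
Reagents that add atoms: none
Why: Acid-catalysed acetal exchange with methanol should remove both MOM groups under conditions mild enough to leave the prenyl alkene, the aryl methyl ether and the secondary carbinol, whose stereocentre is not involved, untouched.

**Compound list**

1 | genistein (5,7-dihydroxy-3-(4-hydroxyphenyl)-4H-chromen-4-one) | O=c1c(-c2ccc(O)cc2)coc2cc(O)cc(O)c12 | starting material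
2 | 5-hydroxy-7,4'-bis(methoxymethoxy)isoflavone | Oc1cc(OCOC)cc2occ(-c3ccc(OCOC)cc3)c(=O)c12 | intermediate
3 | 5-hydroxy-6,8-diiodo-7,4'-bis(methoxymethoxy)isoflavone | Oc1c(I)c(OCOC)c(I)c2occ(-c3ccc(OCOC)cc3)c(=O)c12 | intermediate
4 | tributyl(3-methylbut-2-en-1-yl)stannane | CC(C)=CC[Sn](CCCC)(CCCC)CCCC | starting material
5 | 5-hydroxy-7,4'-bis(methoxymethoxy)-6,8-bis(3-methylbut-2-en-1-yl)isoflavone | Oc1c(CC=C(C)C)c(OCOC)c(CC=C(C)C)c2occ(-c3ccc(OCOC)cc3)c(=O)c12 | intermediate
6 | chlorodimethylsilane | C[SiH](C)Cl | starting material
7 | 5-(dimethylsilyloxy)-7,4'-bis(methoxymethoxy)-6,8-bis(3-methylbut-2-en-1-yl)isoflavone | C[SiH](C)Oc1c(CC=C(C)C)c(OCOC)c(CC=C(C)C)c2occ(-c3ccc(OCOC)cc3)c(=O)c12 | intermediate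
8 | cyclic silyl ether, SiMe2 bridging O5 and C2'' (1,2-oxasilinane ring; isopropyl on C2'', S), 7,4'-bis(methoxymethoxy)-8-(3-methylbut-2-en-1-yl)isoflavone | C[Si]1(C)Oc2c(C[C@H]1C(C)C)c(OCOC)c(CC=C(C)C)c1occ(-c3ccc(OCOC)cc3)c(=O)c21 | intermediate
9 | 5-hydroxy-6-[(2S)-2-hydroxy-3-methylbutyl]-7,4'-bis(methoxymethoxy)-8-(3-methylbut-2-en-1-yl)isoflavone | Oc1c(C[C@H](O)C(C)C)c(OCOC)c(CC=C(C)C)c2occ(-c3ccc(OCOC)cc3)c(=O)c12 | intermediate
10 | 6-[(2S)-2-hydroxy-3-methylbutyl]-5-methoxy-7,4'-bis(methoxymethoxy)-8-(3-methylbut-2-en-1-yl)isoflavone | COc1c(C[C@H](O)C(C)C)c(OCOC)c(CC=C(C)C)c2occ(-c3ccc(OCOC)cc3)c(=O)c12 | intermediate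
11 | 7-hydroxy-6-[(2S)-2-hydroxy-3-methylbutyl]-3-(4-hydroxyphenyl)-5-methoxy-8-(3-methylbut-2-en-1-yl)-4H-chromen-4-one (CNP0323282.1) | COc1c(C[C@H](O)C(C)C)c(O)c(CC=C(C)C)c2occ(-c3ccc(O)cc3)c(=O)c12 | target

**Step count.** Total: 8 steps. Longest linear sequence: 8 steps, from genistein 1 to target 11.

**Steps most likely to fail**

1. Step 5. The trisubstituted alkene may not insert in the 6-exo mode, the catalyst may instead reduce the pyranone carbonyl peri to O5, or facial selectivity at C2'' may be poor. The fallback uses known chemistry and keeps the O5 tether for site selection only. It sets out from 7, which is closed without asymmetric induction by platinum-catalysed intramolecular hydrosilylation of the alkenyl silyl ether (Karstedt catalyst Pt2[(CH2=CHSiMe2)2O]3, zerovalent platinum, toluene, 60 °C) to give the racemic cyclic silyl ether F1. Oxidation with H2O2/KF/KHCO3 as in step 6 gives the racemic 5-hydroxy-6-(2-hydroxy-3-methylbutyl) compound F2. This is resolved by preparative chromatography on a chiral stationary phase (amylose tris(3,5-dimethylphenylcarbamate)); the (S)-enantiomer is compound 9, where the route is rejoined.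

2. Step 3. The prenyl group may be transferred through its tertiary terminus, giving 1,1-dimethylallyl isomers at one or both of the flanked positions. The fallback sets out from 3: twofold Stille coupling with allyltributylstannane (Pd(PPh3)4, DMF, 90 °C), in which both allyl termini are alike, gives the 6,8-diallyl compound F3. Double cross-metathesis with 2-methylbut-2-ene (second-generation Grubbs catalyst RuCl2(=CHPh)(H2IMes)(PCy3), CH2Cl2, 40 °C) turns each allyl group into a prenyl group and comes back to the route at 5.

3. Step 8. While the acetals are cleaved, acid may promote addition of the freed 7-hydroxyl to the neighbouring 8-prenyl alkene (chroman formation) or hydration of that alkene. The fallback sets out from 10 and avoids Brønsted acid. TMSOTf/2,2'-bipyridyl in CH2Cl2 (0 °C → rt) exchanges both aryl MOM ethers for aryl trimethylsilyl ethers and silylates the 2''-hydroxyl, giving the tris(trimethylsilyl) ether F4. K2CO3 in MeOH at rt then removes the three silyl groups and arrives at 11.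

**Further compounds**

F1 | step 5 | racemic cyclic silyl ether (SiMe2 bridging O5 and C2''), 7,4'-bis(methoxymethoxy)-8-(3-methylbut-2-en-1-yl)isoflavone | C[Si]1(C)Oc2c(CC1C(C)C)c(OCOC)c(CC=C(C)C)c1occ(-c3ccc(OCOC)cc3)c(=O)c21
F2 | step 5 | racemic 5-hydroxy-6-(2-hydroxy-3-methylbutyl)-7,4'-bis(methoxymethoxy)-8-(3-methylbut-2-en-1-yl)isoflavone | Oc1c(CC(O)C(C)C)c(OCOC)c(CC=C(C)C)c2occ(-c3ccc(OCOC)cc3)c(=O)c12
F3 | step 3 | 6,8-diallyl-5-hydroxy-7,4'-bis(methoxymethoxy)isoflavone | Oc1c(CC=C)c(OCOC)c(CC=C)c2occ(-c3ccc(OCOC)cc3)c(=O)c12
F4 | step 8 | 5-methoxy-8-(3-methylbut-2-en-1-yl)-7,4'-bis(trimethylsilyloxy)-6-[(2S)-3-methyl-2-(trimethylsilyloxy)butyl]isoflavone | COc1c(C[C@H](O[Si](C)(C)C)C(C)C)c(O[Si](C)(C)C)c(CC=C(C)C)c2occ(-c3ccc(O[Si](C)(C)C)cc3)c(=O)c12
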